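The data were generated by integration with constants of no real substance, and the scatter is random.

In a one-step world starting material takes up one gas and becomes target, and the bench rule is to extend the straight line of the readings until the charge is used.

all flasks: gas phase 2.2 mM (held)
- summer: starting material 20 mM; the very flask that is asked about, followed so far
- autumn: starting material 30 mM; run made earlier
- flask: starting material 20 mM; time 3.0 min

| run | time / s | target / % |
|---|---|---|
| summer | 10.0 | 10 |
| summer | 15.0 | 13 |
| summer | 25.0 | 23 |
| summer | 40.0 | 32 |
| summer | 50.0 | 40 |
| autumn | 10.0 | 7 |
| autumn | 12.0 | 9 |
| autumn | 20.0 | 13 |
| autumn | 30.0 | 18 |
| autumn | 40.0 | 25 |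
| autumn | 60.0 | 34 |
| autumn | 80.0 | 40 |

(scatter of a reading: 1.5 percentage points)

- at the start none of the gas phase is in solution

- green: doubling the transfer coefficient of the gas phase, all else as stated
- ochre: doubling the saturation concentration of gas phase, all else as stated

- how much target there is at 3.0 min, in percent of the starting material charged
- the change that raises the amount of target at 3.0 min, in percent of the starting material charged most ("none" if none brings more than 2 percentage points) (green / ochre / none)
- amount of target at 3.0 min, in percent of the starting material charged, after ochre

The summer run forms target at 0.160 mM s⁻¹ up to its last reading and the autumn run at 0.150 mM s⁻¹, about the same although the charges differ. That match makes the gas supply look like the rate-limiting step, and the summer figure is taken as a low estimate of gas delivered per second, since it counts target formed and leaves out gas that has gone anywhere else.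

The straight line then gives 144 % of the charge at 3.0 min, which is impossible. The border is the gas count, gas delivered up to a given time per starting material charged, estimated at 1.44 for this flask. The rule stops at a count of one, reached on this estimate at 2.08 min, earlier than the asked time.

Beyond the border, the gas needs a taker. At 40.0 s the summer run holds 6.40 mM of target and the autumn run 7.50 mM, less with less starting material, a reading that hints that target takes gas too. The reckoning here assumes that it takes one more. The gas balance, with gas still in solution set aside, then allows this flask no more than two minus the count, 56.0 % target. Taking green and ochre each to double the gas delivered puts the count at 2.88, above two, so the balance holds out less target than for this flask as it stands. This reckoning therefore answers none.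

The forecast says 76 %, ochre and 95 %, higher than this ceiling: “Ochre should nearly complete the reaction”.

The flask gives 37.6 %, best none, and 0.341 % after ochre; green changes target by −33 percentage points and ochre by −37 points.

    dissolved gas + target → over-reaction product (k = 9.70 M⁻¹ s⁻¹)
    gas phase ⇌ dissolved gas, rate k2*(csat - [dissolved gas]) (kL = 0.0930 s⁻¹)
    starting material → decomposition product (k = 3.50 × 10⁻⁵ s⁻¹)
    dissolved gas + target → over-reacted product (k = 9.80 M⁻¹ s⁻¹)
    starting material + dissolved gas ⇌ target (K = 18000 M⁻¹, k = 67.0 M⁻¹ s⁻¹)

At 1.39 min, with an estimated count of 0.667, this flask makes target 1.78 times faster than it uses it up, each step taken net. At 3.00 min, with the count past one, the rate of making over the rate of using has fallen to 0.252. The neighbouring flask charged with 8.0 mM, with a count of 3.60 reckoned at the summer figure, holds 2.98 % target beside 48.6 % over-reacted product at 3.0 min.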